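A direct plan would take 2,4,6-trihydroxybenzaldehyde through O-prenylation, Claisen shift and bis-silylation to aldehyde A1, then by dibromo-olefination and copper-catalysed C–O closure to the 2-bromobenzofuran A2.
Lithiated A2 would be added to the ethoxycyclobutenone A3 (from thermal dimerisation of a prenylated ynol ether) to give the aryl cyclobutenone A4.
Ring B would be closed last by a Danheiser benzannulation of A4 with the ynol ether A5, and fluoride would strip the silyl and 2-(trimethylsilyl)ethyl groups from A6.
Its weakest steps would be, first, the bis-silylation that must leave free only the hydroxyl between the formyl group and the quaternary carbon: two chelated ortho hydroxyls differ little, and this choice alone decides which oxygen closes the furan.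
Second, the late benzannulation: four pericyclic events in one flask on the most valuable intermediate, with a heat-sensitive ynol ether and three alkenes that can trap the ketenes, after four steps spent on two ynol ethers and a cyclobutenone.
Third, the final fluoride cleavage of an aryl 2-(trimethylsilyl)ethyl ether, which has little precedent and would otherwise call for acid on ortho-prenyl phenols.

Plan of the new route
The retrosynthesis cuts the furan bond O1–C2 first (formed last), then C1'–C2' and C1'–C6' of ring B (benzofuran numbering, ring B atoms primed).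
Feature used: ring B is a symmetric 5-substituted resorcinol whose C1' bears no oxygen and lies between the two prenylated carbons, so C2'–C6' is the chain of one symmetric 1,3-diketone (12) and C1' can come from a carboxyl carbon.
That carboxyl carbon is the lactone carbonyl of the 3-methoxycoumarin 9; its C3 and C4 are C2 and C3 of the benzofuran and its ring oxygen is O1, so the fold that makes ring B also opens the pyranone.
Ring order: ring A (bought as phloroglucinol), ring B (step 7), furan (step 8, enol ether closure with loss of methanol).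
O1 needs no selective protection, since it carries the prenyl group into the Claisen shift and then becomes the lactone oxygen; no ynol ether or cyclobutenone is needed; only MOM ethers are removed at the end, with dilute acid.
Key step: step 7

Step 1
Reactants: 1 phloroglucinol (benzene-1,3,5-triol)
Product: 2 3,5-bis(methoxymethoxy)phenol
Conditions: NaH (2.0 equiv), DMF, 0 °C; MOMCl (2.0 equiv), 0 → 20 °C; chromatography
Reagents that add atoms: chloromethyl methyl ether, COCCl
Why: Williamson-type acetalisation of two of the three equivalent phenoxides should give the bis-ether, which is separated from mono- and tris-ether, a statistical step that is acceptable only because it is the first one and uses the cheapest material.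

Step 2
Reactants: 2 3,5-bis(methoxymethoxy)phenol; 3 1-bromo-3-methylbut-2-ene (prenyl bromide)
Product: 4 1,3-bis(methoxymethoxy)-5-[(3-methylbut-2-en-1-yl)oxy]benzene
Conditions: K2CO3 (1.5 equiv), 3 (1.2 equiv), acetone, 56 °C
Reagents that add atoms: none
Why: Williamson etherification with carbonate in acetone should alkylate the phenoxide at oxygen (SN2 at the primary allylic carbon) and not at carbon.

Step 3
Reactants: 4 1,3-bis(methoxymethoxy)-5-[(3-methylbut-2-en-1-yl)oxy]benzene
Product: 5 3,5-bis(methoxymethoxy)-2-(2-methylbut-3-en-2-yl)phenol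
Conditions: PhNEt2, 190 °C, sealed tube, argon
Reagents that add atoms: none
Why: Aromatic Claisen rearrangement ([3,3]-sigmatropic shift) joins the CMe2 terminus to one of two equivalent ortho carbons, whose hydrogen lets the dienone enolise before a Cope shift to the para carbon, and the hydroxyl set free is by construction the one next to the quaternary carbon, the future O1.

Step 4
Reactants: 5 3,5-bis(methoxymethoxy)-2-(2-methylbut-3-en-2-yl)phenol
Product: 6 2-hydroxy-4,6-bis(methoxymethoxy)-3-(2-methylbut-3-en-2-yl)benzaldehyde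
Conditions: MgCl2 (2 equiv), Et3N (4 equiv), (CH2O)n (6 equiv), MeCN, 80 °C; aq. citric acid
Reagents that add atoms: paraformaldehyde, C=O
Why: Magnesium-mediated ortho-formylation (Casnati–Skattebøl) delivers formaldehyde through the chloromagnesium phenoxide (ArOMgCl) to the only free ortho carbon and oxidises the benzylic alkoxide with a second formaldehyde, a reaction that is standard for 2-tert-alkylphenols and basic enough to spare the MOM ethers.

Step 5
Reactants: 6 2-hydroxy-4,6-bis(methoxymethoxy)-3-(2-methylbut-3-en-2-yl)benzaldehyde; 7 methoxyacetyl chloride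
Product: 9 3-methoxy-5,7-bis(methoxymethoxy)-8-(2-methylbut-3-en-2-yl)-2H-chromen-2-one, via 2-formylaryl methoxyacetate 8 (not isolated)
Conditions: 7 (1.5 equiv), K2CO3 (4 equiv), MeCN, 0 → 20 °C; then DBU (0.3 equiv), 70 °C
Reagents that add atoms: none
Why: O-acylation followed by intramolecular aldol condensation of the ester enolate on the ortho-formyl group (Perkin–Oglialoro-type coumarin synthesis, acid chloride variant) should give the coumarin, the tether forcing the aryl group cis to the carbonyl, which an intermolecular olefination would not do, while the 3-methoxy group masks the future C2 ketone.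

Step 6
Reactants: 10 acetylacetone (pentane-2,4-dione); 3 1-bromo-3-methylbut-2-ene (two equivalents)
Product: 12 2,12-dimethyltrideca-2,11-diene-6,8-dione, via lithium enolate of 8-methylnon-7-ene-2,4-dione 11 (not isolated)
Conditions: LiN(i-Pr)2 (2.05 equiv), THF, −78 → 0 °C; 3 (1.0 equiv), −78 → 0 °C; LiN(i-Pr)2 (1.05 equiv), −78 → 0 °C; 3 (1.0 equiv), −78 → 20 °C; aq. NH4Cl
Reagents that add atoms: none
Why: Hauser–Harris γ-alkylation of a 1,3-diketone dianion, run twice in one flask, should give the symmetric diketone, because the terminal carbanion is far more nucleophilic than the central enolate and the second dianion forms at the remaining methyl group in preference to the substituted methylene.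

Step 7
Reactants: 9 3-methoxy-5,7-bis(methoxymethoxy)-8-(2-methylbut-3-en-2-yl)-2H-chromen-2-one; 12 2,12-dimethyltrideca-2,11-diene-6,8-dione
Product: 15 5-[(E)-2-[2-hydroxy-4,6-bis(methoxymethoxy)-3-(2-methylbut-3-en-2-yl)phenyl]-1-methoxyethenyl]-4,6-bis(3-methylbut-2-en-1-yl)benzene-1,3-diol (ring A cis to ring B), via dilithiated diketone 13 (not isolated), via ring-opened triketone 14 (not isolated)
Conditions: LiN(i-Pr)2 (4.4 equiv), 12 (2.2 equiv), THF, −78 → 0 °C; 9 (1.0 equiv), −78 → 0 °C; then MeOH, 0.5 M aq. K2CO3, 40 °C; aq. NH4Cl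
Reagents that add atoms: none
Why: Proposed new method: the terminal carbanion of dilithiated 12 adds to the lactone carbonyl of 9, the tetrahedral intermediate expels the aryloxide O1 and opens the pyranone (Claisen acylation, bond C1'–C6'), the second equivalent of dianion deprotonates triketone 14, and in aqueous carbonate, where the 2-substituted diketone unit is largely protonated and its C1' ketone free, the other α' carbon (C2') adds to C1' (bond C1'–C2'), after which loss of hydroxide and two enolisations give the resorcinol. The closest known reactions are the acylation of 1,3-diketone dianions by esters, cinnamates included, to 1,3,5-triketones and the base-induced aldol cyclodehydration of such triketones to 5-substituted resorcinols (Collie–Harris polyketide folding), whereas a coumarin lactone as acyl donor and a 2-methoxyenone as aldol acceptor are untested. Ring B closes by a 6-(enolendo)-exo-trig intramolecular aldol condensation, the only carbocyclisation of 14 that gives a six-membered ring, aromatisation makes it irreversible, and the competing O-cyclisation to a 4-pyranone needs acid and is not expected in base. No stereocentre is formed, since C6' of 14 is racemic and becomes aromatic and the alkene geometry of 15, inherited from the lactone, is lost in the next step. The step needs 1,2- over 1,4-addition to the coumarin, which should be secured because the localised lithium-bound carbanion is a hard nucleophile, the aryl ester is an activated acyl donor, and C4 is the β-carbon of an enol ether, bonded to a 2,4,6-trioxygenated ring and screened by the peri OMOM group. As 12 is symmetric it does not matter which end acylates, and the phenoxide released is the only unprotected oxygen of ring A.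

Step 8
Reactants: 15 5-[(E)-2-[2-hydroxy-4,6-bis(methoxymethoxy)-3-(2-methylbut-3-en-2-yl)phenyl]-1-methoxyethenyl]-4,6-bis(3-methylbut-2-en-1-yl)benzene-1,3-diol
Product: 17 2-[3,5-dihydroxy-2,6-bis(3-methylbut-2-en-1-yl)phenyl]-7-(2-methylbut-3-en-2-yl)-1-benzofuran-4,6-diol (target, achiral), via benzofuran bis(methoxymethyl) ether 16 (not isolated)
Conditions: PPTS (0.1 equiv), MeOH, 25 °C; then HCl (1.25 M in MeOH), 25 → 40 °C; aq. NaHCO3
Reagents that add atoms: none
Why: Acid-catalysed 5-exo addition of the only free hydroxyl of ring A (O1) to the enol ether (protonation at C3, oxocarbenium ion at C2) and loss of methanol from the mixed ketal should aromatise the furan before the MOM ethers at O4 and O6 are cleaved by acetal exchange, so the other ortho oxygen cannot compete, and dilute methanolic HCl is the usual reagent for MOM removal beside ortho-prenyl phenols.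

Compound list
1 | phloroglucinol (benzene-1,3,5-triol) | Oc1cc(O)cc(O)c1 | starting material
2 | 3,5-bis(methoxymethoxy)phenol | COCOc1cc(O)cc(OCOC)c1 | intermediate
3 | 1-bromo-3-methylbut-2-ene (prenyl bromide) | CC(C)=CCBr | starting material
4 | 1,3-bis(methoxymethoxy)-5-[(3-methylbut-2-en-1-yl)oxy]benzene | COCOc1cc(OCOC)cc(OCC=C(C)C)c1 | intermediate
5 | 3,5-bis(methoxymethoxy)-2-(2-methylbut-3-en-2-yl)phenol | COCOc1cc(O)c(C(C)(C)C=C)c(OCOC)c1 | intermediate
6 | 2-hydroxy-4,6-bis(methoxymethoxy)-3-(2-methylbut-3-en-2-yl)benzaldehyde | O=Cc1c(O)c(C(C)(C)C=C)c(OCOC)cc1OCOC | intermediate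
7 | methoxyacetyl chloride | COCC(Cl)=O | starting material
8 | 2-formyl-3,5-bis(methoxymethoxy)-6-(2-methylbut-3-en-2-yl)phenyl 2-methoxyacetate (not isolated) | COCC(=O)Oc1c(C=O)c(OCOC)cc(OCOC)c1C(C)(C)C=C | intermediate
9 | 3-methoxy-5,7-bis(methoxymethoxy)-8-(2-methylbut-3-en-2-yl)-2H-chromen-2-one | COc1cc2c(OCOC)cc(OCOC)c(C(C)(C)C=C)c2oc1=O | intermediate
10 | acetylacetone (pentane-2,4-dione) | CC(=O)CC(C)=O | starting material
11 | lithium enolate of 8-methylnon-7-ene-2,4-dione (not isolated) | [Li+].CC(=O)C=C([O-])CCC=C(C)C | intermediate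
12 | 2,12-dimethyltrideca-2,11-diene-6,8-dione | CC(C)=CCCC(=O)CC(=O)CCC=C(C)C | intermediate
13 | dilithio derivative of 12, carbanion at C5 and enolate across C6–C8 (not isolated) | [Li+].[Li+].CC(C)=CC[CH-]C(=O)C=C([O-])CCC=C(C)C | intermediate
14 | (1E)-1-[2-hydroxy-4,6-bis(methoxymethoxy)-3-(2-methylbut-3-en-2-yl)phenyl]-2-methoxy-11-methyl-4-(3-methylbut-2-en-1-yl)dodeca-1,10-diene-3,5,7-trione, racemic at C4, present as its lithium salts (not isolated) | COCOc1cc(OCOC)c(C(C)(C)C=C)c(O)c1/C=C(/OC)C(=O)C(CC=C(C)C)C(=O)CC(=O)CCC=C(C)C | intermediate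
15 | 5-[(E)-2-[2-hydroxy-4,6-bis(methoxymethoxy)-3-(2-methylbut-3-en-2-yl)phenyl]-1-methoxyethenyl]-4,6-bis(3-methylbut-2-en-1-yl)benzene-1,3-diol | COCOc1cc(OCOC)c(C(C)(C)C=C)c(O)c1/C=C(/OC)c1c(CC=C(C)C)c(O)cc(O)c1CC=C(C)C | intermediate
16 | 5-[4,6-bis(methoxymethoxy)-7-(2-methylbut-3-en-2-yl)-1-benzofuran-2-yl]-4,6-bis(3-methylbut-2-en-1-yl)benzene-1,3-diol (not isolated) | C=CC(C)(C)c1c(OCOC)cc(OCOC)c2cc(-c3c(CC=C(C)C)c(O)cc(O)c3CC=C(C)C)oc12 | intermediate
17 | 2-[3,5-dihydroxy-2,6-bis(3-methylbut-2-en-1-yl)phenyl]-7-(2-methylbut-3-en-2-yl)-1-benzofuran-4,6-diol (CNP0115465.0, achiral) | C=CC(C)(C)c1c(O)cc(O)c2cc(-c3c(CC=C(C)C)c(O)cc(O)c3CC=C(C)C)oc12 | target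

Total step count: 8. Longest linear sequence: 7 (steps 1, 2, 3, 4, 5, 7, 8); step 6 is the one-step side branch.

Steps most likely to fail

Step 7. The dianion may add to C4 of the coumarin instead of the lactone carbonyl. The triketone may also close too slowly (unactivated α' carbon, conjugated acceptor), so that retro-Claisen cleavage or O-cyclisation on work-up takes over. The fallback sets out from 12 and 5 and comes back at 17; it builds ring B apart from ring A on a simple, non-enolisable ester and joins the halves by alkyne chemistry.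
- Dilithiated 12 would be acylated with methyl dimethoxyacetate and the triketone closed with aqueous KOH onto the α,α-dimethoxy ketone, to give 5-(dimethoxymethyl)-4,6-bis(3-methylbut-2-en-1-yl)benzene-1,3-diol F1.
- NaH and MOMCl would give 2-(dimethoxymethyl)-4,6-bis(methoxymethoxy)-1,3-bis(3-methylbut-2-en-1-yl)benzene F2.
- PPTS in acetone–water would free 3,5-bis(methoxymethoxy)-2,6-bis(3-methylbut-2-en-1-yl)benzaldehyde F3.
- The Ohira–Bestmann reagent (dimethyl (1-diazo-2-oxopropyl)phosphonate, K2CO3, MeOH) would give 2-ethynyl-4,6-bis(methoxymethoxy)-1,3-bis(3-methylbut-2-en-1-yl)benzene F4.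
- Phenol 5 would be iodinated ortho to the hydroxyl (NIS, CH2Cl2, −20 °C) to 2-iodo-3,5-bis(methoxymethoxy)-6-(2-methylbut-3-en-2-yl)phenol F5; the isomer iodinated between the two MOM ethers would be removed by chromatography.
- Sonogashira coupling of F4 with F5 and 5-endo cyclisation of the free O1 hydroxyl in the same flask (PdCl2(PPh3)2, CuI, Et3N, DMF, 70 °C) would give 2-[3,5-bis(methoxymethoxy)-2,6-bis(3-methylbut-2-en-1-yl)phenyl]-4,6-bis(methoxymethoxy)-7-(2-methylbut-3-en-2-yl)-1-benzofuran F6.
- Methanolic HCl would then give 17.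

Step 8. While the MOM ethers are cleaved, the acid may cyclise the ortho-prenyl phenols of ring B to chromans or add methanol to the alkenes. The fallback sets out from 15 and comes back at 17; it masks the phenols that cause the damage and removes the MOM groups without protic acid.
- PPTS alone would close the furan and 16 would be isolated.
- Ac2O in pyridine would give 5-[4,6-bis(methoxymethoxy)-7-(2-methylbut-3-en-2-yl)-1-benzofuran-2-yl]-4,6-bis(3-methylbut-2-en-1-yl)-1,3-phenylene diacetate F7.
- ZnBr2 and n-PrSH in CH2Cl2 at 0 °C would cleave the MOM ethers by Lewis acid and thiol capture, to give 5-[4,6-dihydroxy-7-(2-methylbut-3-en-2-yl)-1-benzofuran-2-yl]-4,6-bis(3-methylbut-2-en-1-yl)-1,3-phenylene diacetate F8.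
- K2CO3 in MeOH would remove the acetates to give 17.

Step 5. O-acylation of the hindered, chelated phenol may be slow and the alkoxyacetate may enolise reluctantly, so that the aryl ester is cleaved before it condenses. The fallback sets out from 6 and comes back at 9; it makes the alkene by intermolecular olefination and sets the geometry afterwards.
- Horner–Wadsworth–Emmons reaction of 6 with methyl 2-(dimethoxyphosphoryl)-2-methoxyacetate (LiCl, DBU, MeCN) would give methyl (2Z)-3-[2-hydroxy-4,6-bis(methoxymethoxy)-3-(2-methylbut-3-en-2-yl)phenyl]-2-methoxyprop-2-enoate F9.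
- Irradiation at 365 nm in MeCN with a trace of DBU would equilibrate the alkene, and the isomer with the aryl group cis to the ester would lactonise to 9.

Further compounds
F1 | step 7 | 5-(dimethoxymethyl)-4,6-bis(3-methylbut-2-en-1-yl)benzene-1,3-diol | COC(OC)c1c(CC=C(C)C)c(O)cc(O)c1CC=C(C)C
F2 | step 7 | 2-(dimethoxymethyl)-4,6-bis(methoxymethoxy)-1,3-bis(3-methylbut-2-en-1-yl)benzene | COC(OC)c1c(CC=C(C)C)c(OCOC)cc(OCOC)c1CC=C(C)C
F3 | step 7 | 3,5-bis(methoxymethoxy)-2,6-bis(3-methylbut-2-en-1-yl)benzaldehyde | O=Cc1c(CC=C(C)C)c(OCOC)cc(OCOC)c1CC=C(C)C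
F4 | step 7 | 2-ethynyl-4,6-bis(methoxymethoxy)-1,3-bis(3-methylbut-2-en-1-yl)benzene | C#Cc1c(CC=C(C)C)c(OCOC)cc(OCOC)c1CC=C(C)C
F5 | step 7 | 2-iodo-3,5-bis(methoxymethoxy)-6-(2-methylbut-3-en-2-yl)phenol | COCOc1cc(OCOC)c(C(C)(C)C=C)c(O)c1I
F6 | step 7 | 2-[3,5-bis(methoxymethoxy)-2,6-bis(3-methylbut-2-en-1-yl)phenyl]-4,6-bis(methoxymethoxy)-7-(2-methylbut-3-en-2-yl)-1-benzofuran | C=CC(C)(C)c1c(OCOC)cc(OCOC)c2cc(-c3c(CC=C(C)C)c(OCOC)cc(OCOC)c3CC=C(C)C)oc12
F7 | step 8 | 5-[4,6-bis(methoxymethoxy)-7-(2-methylbut-3-en-2-yl)-1-benzofuran-2-yl]-4,6-bis(3-methylbut-2-en-1-yl)-1,3-phenylene diacetate | C=CC(C)(C)c1c(OCOC)cc(OCOC)c2cc(-c3c(CC=C(C)C)c(OC(C)=O)cc(OC(C)=O)c3CC=C(C)C)oc12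
F8 | step 8 | 5-[4,6-dihydroxy-7-(2-methylbut-3-en-2-yl)-1-benzofuran-2-yl]-4,6-bis(3-methylbut-2-en-1-yl)-1,3-phenylene diacetate | C=CC(C)(C)c1c(O)cc(O)c2cc(-c3c(CC=C(C)C)c(OC(C)=O)cc(OC(C)=O)c3CC=C(C)C)oc12
F9 | step 5 | methyl (2Z)-3-[2-hydroxy-4,6-bis(methoxymethoxy)-3-(2-methylbut-3-en-2-yl)phenyl]-2-methoxyprop-2-enoate | COCOc1cc(OCOC)c(C(C)(C)C=C)c(O)c1/C=C(\OC)C(=O)OC
A1 | direct plan | 2-hydroxy-3-(2-methylbut-3-en-2-yl)-4,6-bis[(triisopropylsilyl)oxy]benzaldehyde | O=Cc1c(O[Si](C(C)C)(C(C)C)C(C)C)cc(O[Si](C(C)C)(C(C)C)C(C)C)c(C(C)(C)C=C)c1O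
A2 | direct plan | 2-bromo-7-(2-methylbut-3-en-2-yl)-4,6-bis[(triisopropylsilyl)oxy]-1-benzofuran | C=CC(C)(C)c1c(O[Si](C(C)C)(C(C)C)C(C)C)cc(O[Si](C(C)C)(C(C)C)C(C)C)c2cc(Br)oc12
A3 | direct plan | 3-ethoxy-2,4-bis(3-methylbut-2-en-1-yl)cyclobut-2-en-1-one, racemic | CCOC1=C(CC=C(C)C)C(=O)C1CC=C(C)C
A4 | direct plan | 3-[7-(2-methylbut-3-en-2-yl)-4,6-bis[(triisopropylsilyl)oxy]-1-benzofuran-2-yl]-2,4-bis(3-methylbut-2-en-1-yl)cyclobut-2-en-1-one, racemic | O=C1C(CC=C(C)C)C(c2cc3c(O[Si](C(C)C)(C(C)C)C(C)C)cc(O[Si](C(C)C)(C(C)C)C(C)C)c(C(C)(C)C=C)c3o2)=C1CC=C(C)C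
A5 | direct plan | trimethyl[2-(ethynyloxy)ethyl]silane | C#COCC[Si](C)(C)C
A6 | direct plan | 2-[3-hydroxy-2,6-bis(3-methylbut-2-en-1-yl)-5-[2-(trimethylsilyl)ethoxy]phenyl]-7-(2-methylbut-3-en-2-yl)-4,6-bis[(triisopropylsilyl)oxy]-1-benzofuran | C=CC(C)(C)c1c(O[Si](C(C)C)(C(C)C)C(C)C)cc(O[Si](C(C)C)(C(C)C)C(C)C)c2cc(-c3c(CC=C(C)C)c(OCC[Si](C)(C)C)cc(O)c3CC=C(C)C)oc12
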